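A direct plan would keep ring A as a bought arene and build ring B atom by atom on its phenol oxygen.
3,5-Dibromo-2-methoxyphenol A1 would be O-alkylated with methyl 2-chloroacetoacetate A2 to the aryloxy keto ester A3, which would be converted in two operations (enol ether formation, then lithium diisopropylamide and Me3SiCl) into the vinylketene silyl acetal A4.
A Diels–Alder reaction of A4 with phenyl vinyl sulfoxide A5, thermal sulfoxide elimination and acid would give the diaryl ether phenol A6, and a double electrophilic bromination would finish ring B.
Weakest would be the cycloaddition/aromatisation: A4, a 1,1,2,3-tetrasubstituted diene with a bulky 2-aryloxy group, would have to reach the s-cis form and add a sluggish dienophile near 110 °C, where silyl ketene acetals degrade, and all of ring B would hang on it.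
Second, the γ-deprotonation on the way to A4: ring A carries a C–H between two bromines that amide bases also lithiate (halogen dance, aryne), and the water-sensitive diene could only be used crude.
Third, the linear run-up: four operations in one line would be spent on a ring that is only a resorcinol monomethyl ether, with the ring A bromines at risk in each.

**Retrosynthetic overview**
Ring A is the 3,5-dibromo-2-methoxyphenyl ring (C1 on the bridging oxygen); ring B is the phenol ring (C1' on the bridging oxygen, C2'–OH, C3'–Br, C5'–Br, C6'–OMe).
The target is cut once, at the C1'–O bond. C1' lies between C2'–OH and C6'–OMe, which makes it the diazo carbon of an o-quinone diazide whose carbonyl oxygen becomes the C2'–OH.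
Ring A phenol 4 and ring B diazo-oxide 9 each receive their two bromines and their methyl ether by directed aromatic chemistry; neither ring is built, and the two are joined last by a Rh2(OAc)4-catalysed carbenoid O–H insertion that re-aromatises ring B as the ether bond forms.
The design has no cycloaddition, no carbocycle construction and no organolithium next to an aryl bromide, and nothing is brominated or methylated after the union; the route is convergent (2 + 3 steps before the coupling).

Key step: step 6

Remark: 9 is drawn as the o-quinone diazide; it is the same compound as the 2-diazoniophenolate zwitterion, and it would be handled only in solution and in the dark.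

Step 1
Reactants: 1 3,5-dibromosalicylaldehyde
Product: 2 3,5-dibromo-2-methoxybenzaldehyde
Conditions: MeI (1.5 equiv), K2CO3 (1.5 equiv), DMF, rt
Reagents that add atoms: iodomethane, CI
Why: Williamson O-methylation of the acidic phenoxide, which has no free ortho or para carbon and can therefore react only on oxygen.

Step 2
Reactants: 2 3,5-dibromo-2-methoxybenzaldehyde
Product: 4 3,5-dibromo-2-methoxyphenol, via aryl formate 3 (not isolated)
Conditions: mCPBA (1.5 equiv), CH2Cl2, 40 °C; then K2CO3 (cat.), MeOH, rt
Reagents that add atoms: meta-chloroperoxybenzoic acid, O=C(OO)c1cccc(Cl)c1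
Why: Baeyer–Villiger (Dakin-type) oxidation in which the ortho-methoxy aryl group should migrate in the Criegee intermediate, followed by methanolysis of the formate, with the aryl bromides and the methyl ether inert to the peracid.

Step 3
Reactants: 5 3-methoxy-2-nitrophenol
Product: 6 4,6-dibromo-3-methoxy-2-nitrophenol
Conditions: Br2 (2.1 equiv), AcOH, rt
Reagents that add atoms: bromine, BrBr
Why: Electrophilic aromatic bromination in which C4 and C6 are each ortho or para to both the hydroxyl and the methoxy group and meta to the nitro group, whereas C5 is meta to both donors, so the bromines should enter only at the carbons that become C5' and C3'.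

Step 4
Reactants: 6 4,6-dibromo-3-methoxy-2-nitrophenol
Product: 7 2-amino-4,6-dibromo-3-methoxyphenol
Conditions: Fe powder (5 equiv), AcOH/EtOH (1:3), 60 °C; filtration and work-up under N2
Reagents that add atoms: none
Why: Béchamp-type dissolving-metal reduction of the nitro group by Fe powder in acetic acid, which proceeds by electron transfer to the nitro group and should leave the aryl bromides untouched, unlike a hydrogenation over Pd/C.

Step 5
Reactants: 7 2-amino-4,6-dibromo-3-methoxyphenol
Product: 9 2,4-dibromo-6-diazo-5-methoxycyclohexa-2,4-dien-1-one, via diazonium hydrogen sulfate 8 (not isolated)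
Conditions: NaNO2 (1.05 equiv), H2SO4, AcOH/H2O, 0 °C; then NaOAc (pH 5), CH2Cl2 extraction, dark; kept as a solution
Reagents that add atoms: sodium nitrite, [Na+].[O-]N=O
Why: Diazotisation of the o-aminophenol gives diazonium ion 8, whose ortho-hydroxyl, acidified by the diazonium group and two bromines, should lose its proton on buffering to give the neutral, extractable o-quinone diazide, and the non-nucleophilic hydrogen sulfate counter-ion avoids displacement of the methoxy group ortho to the diazonium group.

Step 6
Reactants: 4 3,5-dibromo-2-methoxyphenol; 9 2,4-dibromo-6-diazo-5-methoxycyclohexa-2,4-dien-1-one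
Product: 10 4,6-dibromo-2-(3,5-dibromo-2-methoxyphenoxy)-3-methoxyphenol
Conditions: Rh2(OAc)4 (2 mol %), 4 (1.5 equiv), 4 Å MS, ClCH2CH2Cl, 70 °C, slow addition of 9, dark
Reagents that add atoms: none
Why: Rh2(OAc)4 should displace nitrogen from 9 to give an electrophilic divalent-rhodium carbenoid at C1'; the oxygen of phenol 4 adds to this carbon to give an oxonium ylide, and proton transfer to the former carbonyl oxygen releases the catalyst and delivers the enol, which here is the aromatic ring B phenol, so the C1'–O bond and the aromaticity of ring B arise in one operation. The closest known reaction type is the Rh2(OAc)4-catalysed O–H insertion of α-diazo ketones and cyclic 2-diazo-1,3-diones into phenols and of 1,2-naphthoquinone diazides into alcohols. No ring is closed and no stereocentre is formed; the step joins two complete rings at the carbon flanked by C2'–O and C6'–OMe, a site that is crowded for Ullmann or SNAr arylation but open as a planar carbenoid. Regiochemistry needs no control, because the new bond can form only at the diazo carbon, which fixes OH, OAr and OMe on three neighbouring carbons. The selectivity needed is O–H insertion over aromatic C–H attack, over capture by the product phenol or by water, and over carbene dimerisation or Wolff ring contraction. Ring A of 4 is deactivated by two bromines; the hydroxyl of 10 is flanked by bromine and aryloxy whereas that of 4 has a free ortho position and is used in excess; sieves exclude water; and slow addition keeps free 9 dilute.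

**Compound list**
1 | 3,5-dibromosalicylaldehyde | O=Cc1cc(Br)cc(Br)c1O | starting material
2 | 3,5-dibromo-2-methoxybenzaldehyde | COc1c(Br)cc(Br)cc1C=O | intermediate
3 | 3,5-dibromo-2-methoxyphenyl formate (not isolated) | COc1c(Br)cc(Br)cc1OC=O | intermediate
4 | 3,5-dibromo-2-methoxyphenol | COc1c(Br)cc(Br)cc1O | intermediate
5 | 3-methoxy-2-nitrophenol | COc1cccc(O)c1[N+](=O)[O-] | starting material
6 | 4,6-dibromo-3-methoxy-2-nitrophenol | COc1c(Br)cc(Br)c(O)c1[N+](=O)[O-] | intermediate
7 | 2-amino-4,6-dibromo-3-methoxyphenol | COc1c(Br)cc(Br)c(O)c1N | intermediate
8 | 3,5-dibromo-2-hydroxy-6-methoxybenzenediazonium hydrogen sulfate (not isolated) | COc1c(Br)cc(Br)c(O)c1[N+]#N.OS(=O)(=O)[O-] | intermediate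
9 | 2,4-dibromo-6-diazo-5-methoxycyclohexa-2,4-dien-1-one | COC1=C(Br)C=C(Br)C(=O)C1=[N+]=[N-] | intermediate
10 | 4,6-dibromo-2-(3,5-dibromo-2-methoxyphenoxy)-3-methoxyphenol | COc1c(Br)cc(Br)cc1Oc1c(O)c(Br)cc(Br)c1OC | target

Total step count: 6. Longest linear sequence: 4 steps (steps 3 to 6, from 5).

**Steps most likely to fail**

Step 6: nitrogen loss from 9 may outrun capture by the phenol, through Wolff-type ring contraction, carbene dimerisation, azo coupling of 9 with 4, or insertion into traces of water. As a fallback, ring B would be carried as a saturated 1,3-dione and aromatised after the ether bond is made. The fallback sets out from 4. 2-Diazocyclohexane-1,3-dione F1, made from cyclohexane-1,3-dione by Regitz diazo transfer (4-acetamidobenzenesulfonyl azide, Et3N, MeCN), would undergo the Rh2(OAc)4-catalysed O–H insertion with 4 (CH2Cl2, 40 °C) to give 2-(3,5-dibromo-2-methoxyphenoxy)cyclohexane-1,3-dione F2. Bromine (3 equiv, AcOH, rt to 50 °C) would brominate an α' carbon (any C2 bromide equilibrating under HBr), lose HBr to the resorcinol and brominate its two activated positions, giving 4,6-dibromo-2-(3,5-dibromo-2-methoxyphenoxy)benzene-1,3-diol F3. Methylation of one of the two equivalent hydroxyls (MeI, 1 equiv, K2CO3, acetone), with recycling of unreacted F3, would come back to the route at 10.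

Step 5: the neutral diazo-oxide may be lost while it is set free and extracted, by photolytic or thermal nitrogen loss with ring contraction or by self-coupling of its diazonium and phenoxide forms near neutral pH. As a fallback, the nitrogen would serve only as a leaving group in acid and the ether bond would be made by a CuI-catalysed Ullmann coupling. The fallback sets out from 7. The cold acidic solution of 8, stable as the diazonium ion, would be treated with KI to give 4,6-dibromo-2-iodo-3-methoxyphenol F4. MOMCl/iPr2NEt would give 1,5-dibromo-3-iodo-2-methoxy-4-(methoxymethoxy)benzene F5. An Ullmann-type coupling with 4 (CuI, picolinic acid, K3PO4, DMSO, 80 °C), in which the C–I bond should react before the C–Br bonds, would give 1,5-dibromo-3-(3,5-dibromo-2-methoxyphenoxy)-2-methoxy-4-(methoxymethoxy)benzene F6. HCl in MeOH would remove the acetal and come back to the route at 10.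

Step 2: hydride may migrate in place of the aryl group in the Criegee intermediate, because the methoxy group between bromine and formyl is twisted out of conjugation and the ring is electron-poor; the formyl carbon would then be over-oxidised instead of excised. As a fallback, the migrating-group competition would be changed by turning the aldehyde into a methyl ketone, so that no hydride is left to migrate. The fallback sets out from 2. MeMgBr (THF, −78 °C), which adds to the aldehyde far faster than it exchanges an aryl bromide, would give racemic 1-(3,5-dibromo-2-methoxyphenyl)ethanol F7. Dess–Martin periodinane (CH2Cl2, rt) would give 1-(3,5-dibromo-2-methoxyphenyl)ethanone F8. Baeyer–Villiger oxidation (mCPBA, CF3CO2H cat., CH2Cl2, rt), in which methyl is the poorest migrating group and the aryl group should therefore move, would give 3,5-dibromo-2-methoxyphenyl acetate F9. Methanolysis (K2CO3, MeOH, rt) would come back to the route at 4.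

**Further compounds**
F1 | step 6 | 2-diazocyclohexane-1,3-dione | [N-]=[N+]=C1C(=O)CCCC1=O
F2 | step 6 | 2-(3,5-dibromo-2-methoxyphenoxy)cyclohexane-1,3-dione | COc1c(Br)cc(Br)cc1OC1C(=O)CCCC1=O
F3 | step 6 | 4,6-dibromo-2-(3,5-dibromo-2-methoxyphenoxy)benzene-1,3-diol | COc1c(Br)cc(Br)cc1Oc1c(O)c(Br)cc(Br)c1O
F4 | step 5 | 4,6-dibromo-2-iodo-3-methoxyphenol | COc1c(Br)cc(Br)c(O)c1I
F5 | step 5 | 1,5-dibromo-3-iodo-2-methoxy-4-(methoxymethoxy)benzene | COCOc1c(Br)cc(Br)c(OC)c1I
F6 | step 5 | 1,5-dibromo-3-(3,5-dibromo-2-methoxyphenoxy)-2-methoxy-4-(methoxymethoxy)benzene | COCOc1c(Br)cc(Br)c(OC)c1Oc1cc(Br)cc(Br)c1OC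
F7 | step 2 | 1-(3,5-dibromo-2-methoxyphenyl)ethanol (racemic) | COc1c(Br)cc(Br)cc1C(C)O
F8 | step 2 | 1-(3,5-dibromo-2-methoxyphenyl)ethanone | COc1c(Br)cc(Br)cc1C(C)=O
F9 | step 2 | 3,5-dibromo-2-methoxyphenyl acetate | COc1c(Br)cc(Br)cc1OC(C)=O
A1 | direct plan | 3,5-dibromo-2-methoxyphenol | COc1c(Br)cc(Br)cc1O
A2 | direct plan | methyl 2-chloroacetoacetate | COC(=O)C(Cl)C(C)=O
A3 | direct plan | methyl 2-(3,5-dibromo-2-methoxyphenoxy)-3-oxobutanoate | COC(=O)C(Oc1cc(Br)cc(Br)c1OC)C(C)=O
A4 | direct plan | (1E)-2-(3,5-dibromo-2-methoxyphenoxy)-1,3-dimethoxy-1-(trimethylsilyloxy)buta-1,3-diene | C=C(OC)/C(Oc1cc(Br)cc(Br)c1OC)=C(/OC)O[Si](C)(C)C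
A5 | direct plan | phenyl vinyl sulfoxide | C=CS(=O)c1ccccc1
A6 | direct plan | 2-(3,5-dibromo-2-methoxyphenoxy)-3-methoxyphenol | COc1cccc(O)c1Oc1cc(Br)cc(Br)c1OC
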